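**Conventions.** TBS = tert-butyldimethylsilyl; Piv = 2,2-dimethylpropanoyl. Atom labels in the prose and in the Why lines are spiro[4.5]decane locants of the target: C1–C4 ring B (C1 the carbinol carbon, C2 the carbon with the side chain), C5 the spiro carbon, C6–C10 ring A (C6 the CH with the three-carbon chain, C7 the alkylidene carbon, C10 the C(OH)Me carbon).

## The problem

28-Deacetylbelamcandal 33 is a spiro[4.5]decane in which a cyclohexane (ring A) and a cyclopentane (ring B) share the quaternary carbon C5. Ring A carries three contiguous stereocentres, namely C6 with a 3-hydroxypropyl chain, C5 and the tertiary carbinol C10; ring B carries the secondary carbinol C1 and, cis to its hydroxyl, the trienyl side chain at C2. C10 is the natural anchor: its oxygen can fix C5 by intramolecular delivery and later C1 by directed hydride delivery, while C5 in turn biases C6 and C2. The fully substituted C7 alkene must hold its formyl group on the side of C6 (Z); with the C6 chain axial the two geometries should differ little in energy, so the geometry has to be built, not equilibrated. The side chain is a 2-(hydroxymethyl) triene with a 1,1-disubstituted terminus that tolerates neither acid, radicals nor strong oxidants, so it has to arrive late. The enal is also fragile (isomerisation, epimerisation at C6 through its dienolate), as is every stage where C1 is a carbonyl next to the free C10 hydroxyl (retro-aldol). What makes the key step possible is that O–C10 and C1 are cis on the adjacent ring-A carbons C10 and C5: a one-carbon unit tied through silicon to that oxygen can reach only the same face of C5.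

## Retrosynthesis

**33 ⇐ 32 ⇐ 31.** No skeletal bond is cut first. The enal is kept as a dioxolane to the end, and the side-chain CH2OH and the C1 hydroxyl are kept together as one lactone carbonyl. This avoids having to tell two primary allylic alcohols apart by oxidation. The forward steps are a 1,2-selective hydride reduction of 31 (which also removes the pivalate) and a mild acetal hydrolysis of 32 that must not isomerise the enal.

**31 ⇐ 25 + 28.** The C=C bond between the lactone α-carbon and the aldehyde carbon of 28 is cut (aldol condensation). The E-alkylidene lactone, with the chain anti to the carbonyl, has exactly the geometry that the target's trisubstituted alkene needs once the carbonyl becomes CH2OH. Cuts further out in the triene would leave that alkene to an olefination with no such bias. Eleven of the thirteen side-chain carbons leave with 28, which comes from ketone 26 through enol triflate 27 by a Heck reaction. The forward reaction must add the lithium enolate 1,2 to a dienal and eliminate to the conjugated isomer.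

**25 ⇐ 23 ⇐ 22 ⇐ 21.** The C1–C2 bond of ring B is cut: a ketyl from the aldehyde on C5 closes onto an enoate. This forms the ring and the two-carbon lactone handle at once, and the chair-like closure should place the ester arm anti to the bulkier C10 side of ring A. The carbinol configuration this closure gives at C1 is expected to be the wrong one. It is therefore erased (ketone 23) and reset by hydride delivered from the C10 hydroxyl, after which the cis hydroxy ester lactonises to 25.

**21 ⇐ 19 ⇐ 18.** The enoate C=C is cut (Wittig), and both aldehydes go back to the primary alcohols of triol 19. In 19 the hydroxymethyl group on C5 comes from the C–Si bond of 18 by oxidation, and the other primary alcohol from the silyl ether of the arm. The forward sequence needs a double oxidation that does not stop at a lactol, and a stabilised ylide that takes only the unhindered aldehyde.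

**18 ⇐ 12 (through 17, 16, 15, 14, 13).** The exocyclic C7 alkene is taken apart bond by bond: C–CHO (formylation of an alkenyllithium), C–CH3 (Negishi coupling) and C7=C (dibromo-olefination of ketone 12). A one-step olefination with a two-carbon reagent would give both geometries. In the dibromide the two bromines differ only by their in-plane neighbours, branched C6 against CH2-8, so the first coupling should go to the open side and the formyl group to the C6 side. The chain is an allyl group until 16, then hydroborated and capped as a pivalate that the last hydride step removes.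

**12 ⇐ 9 (through 11, 10).** The C6–allyl bond is cut. Ketone 9 enolises kinetically at C8, away from the quaternary carbon. It is therefore first dehydrogenated to enone 10, whose only enolisable position is C6. Alkylation to 11 and conjugate reduction follow. The forward alkylation must put the allyl group anti to the arm on C5.

**9 ⇐ 8 (key step).** The C5–CH2 bond and the oxasilolane ring are cut. A radical on the silicon-bound carbon adds 5-exo to the enone β-carbon, and the tether allows only the face that carries the C10 oxygen. A but-3-enyl arm on C5 would put a terminal alkene five atoms from the α-keto radical formed in this step, inviting a second 5-exo closure. The arm is therefore a saturated 3-silyloxypropyl group. Its three carbons become C4, C3 and C2.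

**8 ⇐ 6 + 7; 6 ⇐ 3 + 4; 3 ⇐ 2 ⇐ 1.** The O–Si bond is cut (silylation with 7). The C3–arm bond of the enone goes back to a Grignard addition to vinylogous ester 3 with hydrolytic carbonyl transposition. The C–O bond at the carbinol carbon goes back to an enantioselective enolate hydroxylation of 2. This is the only stereocentre not set under substrate control. The route starts from commercial 1, 4 and 7.

## Roads not taken

**Alternative 1:** The tetrasubstituted C7 alkene is cut, and is formed forwards by ring-closing metathesis of diene A2 to the cycloheptene-fused lactone A1 with the second-generation Hoveyda–Grubbs catalyst.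
- Merits: the seven-membered ring ties the future formyl carbon to the C6 chain, so the Z geometry is enforced. One glycol cleavage then releases both the enal and the chain terminus.
- Weak points: closing two 1,1-disubstituted alkenes to a tetrasubstituted one in a seven-membered ring is among the least favourable metatheses. The chain needs two sacrificial oxygen stereocentres. The saturated and conjugated aldehydes must be told apart after cleavage. The plan says nothing about how C5, C1 and C2 are made.
- Comparison: on enal geometry this road is better than the chosen plan, which relies on steric site selection in dibromide 13. The chosen plan sets against it bond-by-bond use of established coupling and exchange chemistry at C7, and a tether that settles the quaternary centre.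

**Alternative 2:** Ring A is cut at two C–C bonds. Forwards, the cyclic β-diketone A3 adds through its α-carbon to the β-carbon of enal A4 under a diarylprolinol silyl ether, and the acetyl methyl of A3 then condenses with the aldehyde to give spiro-enedione A5.
- Merits: one catalytic asymmetric step makes the spiro centre, C6 and ring A, with the chain already in place. In that respect it is shorter and cleaner than steps 6–8 here.
- Weak points: in A5 C10 is still a ketone on a non-enolisable 1,3-diketone. Its methyl carbinol would come from an intermolecular methyl addition with no tether, on a substrate prone to retro-Claisen cleavage and with a second ketone to distinguish. C7 is a CH2 that needs an allylic oxidation and a transposition before any alkylidene can be built. Ring B has no handle at C2.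
- Comparison: the chosen plan sets against it a C10 carbinol of fixed configuration that controls C5, and the ring-A oxygen already at C7.

**Alternative 3:** The lactone is cut at C2–C and C1–O. Forwards, Mn(OAc)3 generates a carboxymethyl radical from the solvent acid; it adds to the ring-B alkene of A6 at the carbon remote from C5, and the oxidised intermediate is closed by the carboxyl oxygen to give A7.
- Merits: one step from cheap reagents, with cis fusion intrinsic and regiochemistry steric. The chosen plan needs steps 16–19 for the same lactone.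
- Weak points: the face of the cyclopentene is chosen at the carbon far from C5, under weak steric bias. Nothing in A6 directs it, so the C1/C2 pair could form on either face. Hot acidic oxidising conditions must be survived by a ketal and a tertiary acetate. The spiro centre is again taken as given.
- Comparison: the chosen plan pays in redox steps but fixes C1 by hydroxyl-directed delivery and C2 by an ordered ring closure.

Key step: step 5

**Assumption:** the oxaziridine of step 2 is taken to discriminate well between the faces of the enolate of 2, by analogy with 2-alkyl-1-tetralone enolates.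

## Route

Step 1
Reactants: 1 3-ethoxycyclohex-2-en-1-one
Product: 2 3-ethoxy-6-methylcyclohex-2-en-1-one (racemic)
Conditions: LiN(i-Pr)2, THF, −78 °C; MeI, −78 → 0 °C
Reagents that add atoms: iodomethane, CI
Why: Stork–Danheiser alkylation: the vinylogous ester is deprotonated kinetically at C6 (α′), not at the γ-carbon, and the enolate is methylated once.

Step 2
Reactants: 2 3-ethoxy-6-methylcyclohex-2-en-1-one
Product: 3 (6S)-3-ethoxy-6-hydroxy-6-methylcyclohex-2-en-1-one
Conditions: NaN(SiMe3)2, THF, −78 °C; [(8,8-dichlorocamphoryl)sulfonyl]oxaziridine (whichever enantiomer delivers (6S)-3), −78 °C; H2O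
Reagents that add atoms: [(8,8-dichlorocamphoryl)sulfonyl]oxaziridine, CC1(C)C2CCC13CS(=O)(=O)N4OC34C2(Cl)Cl
Why: Davis asymmetric enolate hydroxylation; the flat, cross-conjugated sodium enolate resembles the 2-alkyl-1-tetralone enolates for which this reagent gives tertiary α-hydroxy ketones with high selectivity. The reagent chooses the enolate face and so sets C10, the only centre made under reagent control.

Step 3
Reactants: 3 (6S)-3-ethoxy-6-hydroxy-6-methylcyclohex-2-en-1-one; 4 (3-bromopropoxy)(tert-butyl)dimethylsilane
Product: 6 (4S)-4-hydroxy-4-methyl-3-[3-(TBSO)propyl]cyclohex-2-en-1-one, via tertiary allylic diol 5 (not isolated)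
Conditions: 4, Mg, THF, rt (Grignard reagent, 2.3 equiv); 3, THF, −78 → 0 °C; then 1 M HCl, 0 °C
Reagents that add atoms: water, O
Why: Stork–Danheiser 1,2-addition and hydrolytic transposition; the first equivalent of Grignard reagent forms the alkoxide, the second adds to the ketone, and dilute acid ionises the new carbinol through the vinylogous oxocarbenium ion to the transposed enone. The carbinol carbon set in step 2 is not touched.

Step 4
Reactants: 6 (4S)-4-hydroxy-4-methyl-3-[3-(TBSO)propyl]cyclohex-2-en-1-one; 7 (bromomethyl)chlorodimethylsilane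
Product: 8 (4S)-4-{[(bromomethyl)dimethylsilyl]oxy}-4-methyl-3-[3-(TBSO)propyl]cyclohex-2-en-1-one
Conditions: Et3N, DMAP (cat.), CH2Cl2, 0 °C → rt
Reagents that add atoms: none
Why: Silylation of a tertiary alcohol with a small chlorosilane under DMAP catalysis, the standard way to install this radical tether; 8 is used without long storage because the Si–O bond is hydrolytically labile.

Step 5
Reactants: 8 (4S)-4-{[(bromomethyl)dimethylsilyl]oxy}-4-methyl-3-[3-(TBSO)propyl]cyclohex-2-en-1-one
Product: 9 cis-fused oxasilolane ketone (3aR,7aS)-2,2,7a-trimethyl-3a-[3-(TBSO)propyl]hexahydro-1,2-benzoxasilol-5(4H)-one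
Conditions: Bu3SnH (1.3 equiv, syringe pump), AIBN (cat.), PhH, 80 °C, 0.01 M
Reagents that add atoms: none
Why: Bu3Sn• abstracts bromine from 8 to give an α-silyl radical, which is nucleophilic and so matched to the electron-poor β-carbon of the enone; the closest known reaction type is the Stork–Nishiyama (bromomethyl)dimethylsilyl ether cyclisation that places a hydroxymethyl equivalent cis to an alcohol. The radical closes 5-exo-trig onto C5, forming the C5–CH2 bond and the oxasilolane; 6-endo attack at the α-carbon is mismatched in polarity and would give an unstabilised radical. The two-atom O–Si tether can reach only the face of C5 that carries the C10 oxygen, so the ring is necessarily cis-fused and the new quaternary centre is set by C10 alone. The α-keto radical left at C6 is reduced by Bu3SnH; because the arm on C5 is saturated no alkene lies within its reach, and a 1,5-hydrogen shift from the arm would lead to the same product. The selectivity needed is cyclisation before reduction of the first radical, which slow addition of Bu3SnH at high dilution should secure.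

Step 6
Reactants: 9 (3aR,7aS)-2,2,7a-trimethyl-3a-[3-(TBSO)propyl]hexahydro-1,2-benzoxasilol-5(4H)-one
Product: 10 (3aR,7aS)-2,2,7a-trimethyl-3a-[3-(TBSO)propyl]-3,3a,4,7a-tetrahydro-1,2-benzoxasilol-5(2H)-one (C8=C9 enone)
Conditions: LiN(i-Pr)2, THF, −78 °C; PhS(Cl)=N-t-Bu, −78 °C
Reagents that add atoms: none
Why: Kinetic deprotonation occurs at C8, away from the quaternary C5, and the lithium enolate is dehydrogenated in one pot by Mukaiyama's sulfinimidoyl chloride. The enone is made so that C6 becomes the only enolisable position.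

Step 7
Reactants: 10 (3aR,7aS)-2,2,7a-trimethyl-3a-[3-(TBSO)propyl]-3,3a,4,7a-tetrahydro-1,2-benzoxasilol-5(2H)-one
Product: 11 (3aR,4S,7aS)-4-allyl-2,2,7a-trimethyl-3a-[3-(TBSO)propyl]-3,3a,4,7a-tetrahydro-1,2-benzoxasilol-5(2H)-one
Conditions: LiN(i-Pr)2, THF, −78 °C; allyl iodide, DMPU, −78 → −40 °C
Reagents that add atoms: 3-iodoprop-1-ene, C=CCI
Why: α′-Alkylation of a cross-conjugated lithium dienolate, which can form only at C6. The allyl group should enter anti to the freely rotating silyloxypropyl arm on C5, on the face of the tied-back CH2–Si bond, which places it cis to the C10 oxygen as the target requires.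

Step 8
Reactants: 11 (3aR,4S,7aS)-4-allyl-2,2,7a-trimethyl-3a-[3-(TBSO)propyl]-3,3a,4,7a-tetrahydro-1,2-benzoxasilol-5(2H)-one
Product: 12 (3aR,4S,7aS)-4-allyl-2,2,7a-trimethyl-3a-[3-(TBSO)propyl]hexahydro-1,2-benzoxasilol-5(4H)-one
Conditions: [(Ph3P)CuH]6, wet PhH, rt
Reagents that add atoms: none
Why: Conjugate reduction with Stryker's reagent [(Ph3P)CuH]6 reduces the enone and leaves the terminal alkene alone. The copper enolate forms on the C8 side and is protonated by water, so C6 is not exposed to base.

Step 9
Reactants: 12 (3aR,4S,7aS)-4-allyl-2,2,7a-trimethyl-3a-[3-(TBSO)propyl]hexahydro-1,2-benzoxasilol-5(4H)-one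
Product: 13 (3aR,4S,7aS)-4-allyl-5-(dibromomethylidene)-2,2,7a-trimethyl-3a-[3-(TBSO)propyl]octahydro-1,2-benzoxasilole
Conditions: CBr4, P(Oi-Pr)3, CH2Cl2, 0 °C → rt
Reagents that add atoms: tetrabromomethane, BrC(Br)(Br)Br
Why: Ramirez gem-dibromo-olefination in its phosphite (Horner–Wadsworth–Emmons) form, the variant that works on ketones; the medium is close to neutral, which protects the α-stereocentre C6.

Step 10
Reactants: 13 (3aR,4S,7aS)-4-allyl-5-(dibromomethylidene)-2,2,7a-trimethyl-3a-[3-(TBSO)propyl]octahydro-1,2-benzoxasilole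
Product: 14 (3aR,4S,5Z,7aS)-4-allyl-5-(1-bromoethylidene)-2,2,7a-trimethyl-3a-[3-(TBSO)propyl]octahydro-1,2-benzoxasilole
Conditions: Me2Zn, Pd(t-Bu3P)2 (cat.), THF, 0 °C → rt
Reagents that add atoms: dimethylzinc, C[Zn]C
Why: Negishi coupling; zerovalent palladium inserts into the C–Br bond that is less hindered in the alkene plane, the one beside CH2-8 and away from branched C6 (trans-selective monoalkylation of 1,1-dibromoalkenes). The methyl group is thus placed trans to C6 and the bromine syn to C6 is kept for the formyl group.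

Step 11
Reactants: 14 (3aR,4S,5Z,7aS)-4-allyl-5-(1-bromoethylidene)-2,2,7a-trimethyl-3a-[3-(TBSO)propyl]octahydro-1,2-benzoxasilole
Product: 15 (2Z)-2-[(3aR,4R,7aS)-4-allyl-2,2,7a-trimethyl-3a-[3-(TBSO)propyl]hexahydro-1,2-benzoxasilol-5(4H)-ylidene]propanal
Conditions: t-BuLi (2.1 equiv), Et2O, −78 °C; DMF, −78 → 0 °C
Reagents that add atoms: N,N-dimethylformamide, CN(C)C=O
Why: Bromine–lithium exchange goes with retention and the alkenyllithium holds its configuration at −78 °C, so formylation gives the Z-enal with CHO beside C6. The low temperature also prevents carbolithiation of the nearby allyl group.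

Step 12
Reactants: 15 (2Z)-2-[(3aR,4R,7aS)-4-allyl-2,2,7a-trimethyl-3a-[3-(TBSO)propyl]hexahydro-1,2-benzoxasilol-5(4H)-ylidene]propanal
Product: 16 2-[(1Z)-1-[(3aR,4R,7aS)-4-allyl-2,2,7a-trimethyl-3a-[3-(TBSO)propyl]hexahydro-1,2-benzoxasilol-5(4H)-ylidene]ethyl]-1,3-dioxolane
Conditions: (Me3SiOCH2)2, Me3SiOTf (cat.), CH2Cl2, −78 °C
Reagents that add atoms: 1,2-bis(trimethylsilyloxy)ethane, C[Si](C)(C)OCCO[Si](C)(C)C
Why: Noyori acetalisation; the aprotic conditions at −78 °C are the ones under which enals are protected without migration or isomerisation of the double bond.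

Step 13
Reactants: 16 2-[(1Z)-1-[(3aR,4R,7aS)-4-allyl-2,2,7a-trimethyl-3a-[3-(TBSO)propyl]hexahydro-1,2-benzoxasilol-5(4H)-ylidene]ethyl]-1,3-dioxolane
Product: 17 3-[(3aR,4R,5Z,7aS)-5-[1-(1,3-dioxolan-2-yl)ethylidene]-2,2,7a-trimethyl-3a-[3-(TBSO)propyl]octahydro-1,2-benzoxasilol-4-yl]propan-1-ol
Conditions: 9-BBN, THF, 0 °C → rt; NaBO3·4H2O, H2O, rt
Reagents that add atoms: sodium perborate tetrahydrate (NaBO3·4H2O), [Na+].[Na+].O[B-]1(O)OO[B-](O)(O)OO1
Why: Anti-Markovnikov hydroboration–oxidation; 9-BBN takes only the terminal alkene and ignores the tetrasubstituted one. Perborate at room temperature oxidises the C–B bond and should leave the C–Si bond for step 15.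

Step 14
Reactants: 17 3-[(3aR,4R,5Z,7aS)-5-[1-(1,3-dioxolan-2-yl)ethylidene]-2,2,7a-trimethyl-3a-[3-(TBSO)propyl]octahydro-1,2-benzoxasilol-4-yl]propan-1-ol
Product: 18 3-[(3aR,4R,5Z,7aS)-5-[1-(1,3-dioxolan-2-yl)ethylidene]-2,2,7a-trimethyl-3a-[3-(TBSO)propyl]octahydro-1,2-benzoxasilol-4-yl]propyl 2,2-dimethylpropanoate
Conditions: t-BuCOCl, pyridine, DMAP (cat.), CH2Cl2, 0 °C → rt
Reagents that add atoms: pivaloyl chloride, CC(C)(C)C(Cl)=O
Why: Acylation of a primary alcohol; the pivalate has no α-hydrogen, withstands fluoride, SmI2 and amide bases, and falls off in the hydride step 24.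

Step 15
Reactants: 18 3-[(3aR,4R,5Z,7aS)-5-[1-(1,3-dioxolan-2-yl)ethylidene]-2,2,7a-trimethyl-3a-[3-(TBSO)propyl]octahydro-1,2-benzoxasilol-4-yl]propyl 2,2-dimethylpropanoate
Product: 19 3-[(1R,2S,3S,6Z)-6-[1-(1,3-dioxolan-2-yl)ethylidene]-3-hydroxy-2-(hydroxymethyl)-2-(3-hydroxypropyl)-3-methylcyclohexyl]propyl 2,2-dimethylpropanoate
Conditions: Bu4NF, THF, rt; then KHCO3, 30% H2O2, MeOH, 45 °C
Reagents that add atoms: hydrogen peroxide, OO
Why: Fluoride removes the TBS ether and activates silicon; Tamao–Kumada oxidation then converts the C–Si bond into the primary C–OH and frees the tertiary hydroxyl. The weakly basic peroxide leaves pivalate and dioxolane intact.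

Step 16
Reactants: 19 3-[(1R,2S,3S,6Z)-6-[1-(1,3-dioxolan-2-yl)ethylidene]-3-hydroxy-2-(hydroxymethyl)-2-(3-hydroxypropyl)-3-methylcyclohexyl]propyl 2,2-dimethylpropanoate
Product: 21 methyl (2E)-5-[(1R,2R,3Z,6S)-3-[1-(1,3-dioxolan-2-yl)ethylidene]-1-formyl-6-hydroxy-6-methyl-2-[3-(PivO)propyl]cyclohexyl]pent-2-enoate, via dialdehyde 20 (not isolated)
Conditions: (COCl)2, DMSO, CH2Cl2, −78 °C; Et3N; then Ph3P=CHCO2Me (1.05 equiv), −20 → 0 °C
Reagents that add atoms: methyl (triphenylphosphoranylidene)acetate, COC(=O)C=P(c1ccccc1)(c1ccccc1)c1ccccc1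
Why: Swern oxidation activates both primary alcohols of the 1,5-diol at once and so avoids the lactol and lactone that slower oxidants would give. The stabilised ylide, used in slight excess, should take only the unhindered aldehyde and leave the one on the quaternary carbon; it gives the E-enoate.

Step 17
Reactants: 21 methyl (2E)-5-[(1R,2R,3Z,6S)-3-[1-(1,3-dioxolan-2-yl)ethylidene]-1-formyl-6-hydroxy-6-methyl-2-[3-(PivO)propyl]cyclohexyl]pent-2-enoate
Product: 22 methyl 2-[(1S,2S,5S,6R,7Z,10S)-7-[1-(1,3-dioxolan-2-yl)ethylidene]-1,10-dihydroxy-10-methyl-6-[3-(PivO)propyl]spiro[4.5]decan-2-yl]acetate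
Conditions: SmI2 (2.5 equiv), MeOH (4 equiv), THF, −78 °C
Reagents that add atoms: none
Why: SmI2 ketyl–olefin cyclisation, 5-exo onto the enoate β-carbon, closes ring B. In the chair-like transition state the more substituted C10 branch of ring A sits pseudo-equatorial, and is further held gauche to the ketyl oxygen by chelation of trivalent samarium to the C10 hydroxyl; the ester arm should therefore end trans to C10 (the required C2 configuration) and anti to the new hydroxyl. The C1 configuration formed here is not needed.

Step 18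
Reactants: 22 methyl 2-[(1S,2S,5S,6R,7Z,10S)-7-[1-(1,3-dioxolan-2-yl)ethylidene]-1,10-dihydroxy-10-methyl-6-[3-(PivO)propyl]spiro[4.5]decan-2-yl]acetate
Product: 23 methyl 2-[(2S,5R,6R,7Z,10S)-7-[1-(1,3-dioxolan-2-yl)ethylidene]-10-hydroxy-10-methyl-1-oxo-6-[3-(PivO)propyl]spiro[4.5]decan-2-yl]acetate
Conditions: Dess–Martin periodinane, NaHCO3, CH2Cl2, 0 °C → rt
Reagents that add atoms: none
Why: Dess–Martin oxidation of a hindered secondary alcohol; the tertiary alcohol is inert, and the buffered, non-basic medium avoids retro-aldol cleavage and epimerisation at C2.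

Step 19
Reactants: 23 methyl 2-[(2S,5R,6R,7Z,10S)-7-[1-(1,3-dioxolan-2-yl)ethylidene]-10-hydroxy-10-methyl-1-oxo-6-[3-(PivO)propyl]spiro[4.5]decan-2-yl]acetate
Product: 25 cis-fused γ-lactone (to O-1) of 2-[(1R,2S,5S,6R,7Z,10S)-7-[1-(1,3-dioxolan-2-yl)ethylidene]-1,10-dihydroxy-10-methyl-6-[3-(PivO)propyl]spiro[4.5]decan-2-yl]acetic acid, via anti-diol hydroxy ester 24 (not isolated)
Conditions: Me4NBH(OAc)3, MeCN/AcOH, −30 °C; then PPTS (cat.), PhMe, 50 °C
Reagents that add atoms: none
Why: Evans–Saksena reduction; the C10 hydroxyl binds boron and delivers hydride to the face of the C1 carbonyl on its own side, so the new hydroxyl is trans to C10 on ring B and cis to the ester arm, which then lactonises. The dioxolane should survive the cold anhydrous acetic acid, as acetals usually do in this reduction.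

Step 20
Reactants: 26 6-methylhept-5-en-2-one
Product: 27 6-methylhepta-1,5-dien-2-yl trifluoromethanesulfonate
Conditions: LiN(i-Pr)2, THF, −78 °C; PhNTf2, −78 → 0 °C
Reagents that add atoms: N-phenylbis(trifluoromethanesulfonimide), O=S(=O)(N(c1ccccc1)S(=O)(=O)C(F)(F)F)C(F)(F)F
Why: Kinetic deprotonation of a methyl ketone at the methyl group and O-triflation of the terminal enolate.

Step 21
Reactants: 27 6-methylhepta-1,5-dien-2-yl trifluoromethanesulfonate
Product: 28 (2E)-8-methyl-4-methylidenenona-2,7-dienal
Conditions: acrolein, Pd(OAc)2 (cat.), PPh3, Et3N, DMF, 60 °C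
Reagents that add atoms: acrolein, C=CC=O
Why: Heck reaction of an enol triflate with an electron-poor alkene; syn β-hydride elimination gives the E-enal. The dienal is used fresh because it can dimerise.

Step 22
Reactants: 25 the cis-fused γ-lactone; 28 (2E)-8-methyl-4-methylidenenona-2,7-dienal
Product: 29 lactone 25 bearing a (2E)-1-hydroxy-8-methyl-4-methylidenenona-2,7-dien-1-yl group on the lactone α-carbon (mixture at the two new centres)
Conditions: LiN(i-Pr)2 (2.2 equiv), THF, −78 °C; 28, −78 °C
Reagents that add atoms: none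
Why: Aldol addition of the lithium lactone enolate, 1,2 to the enal at low temperature; the first equivalent of base goes to the tertiary hydroxyl. The two new centres are removed in step 23.

Step 23
Reactants: 29 the aldol adduct
Product: 31 lactone 25 bearing a (2E)-8-methyl-4-methylidenenona-2,7-dien-1-ylidene group on the lactone α-carbon with the new exocyclic alkene E, via allylic mesylate 30 (not isolated)
Conditions: MsCl, Et3N, CH2Cl2, 0 °C; then DBU, 0 °C → rt
Reagents that add atoms: none
Why: Mesylation of the secondary alcohol and E1cB elimination through the lactone enolate; α-alkylidene γ-lactones form mainly as the E isomer (chain anti to the carbonyl), which is the geometry the target needs. The hindered tertiary alcohol is not sulfonylated.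

Step 24
Reactants: 31 the E-alkylidene lactone
Product: 32 2-[(1Z)-1-[(1R,2S,5S,6R,10S)-1,10-dihydroxy-2-[(2E,4E)-1-hydroxy-10-methyl-6-methylideneundeca-2,4,9-trien-2-yl]-6-(3-hydroxypropyl)-10-methylspiro[4.5]decan-7-ylidene]ethyl]-1,3-dioxolane
Conditions: i-Bu2AlH (8 equiv), CH2Cl2, −78 → 0 °C; aq. potassium sodium tartrate
Reagents that add atoms: none
Why: 1,2-Reduction of the unsaturated lactone to the allylic alcohol and the C1 hydroxyl; the same reagent cleaves the pivalate. The acetal is inert to i-Bu2AlH at or below 0 °C.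

Step 25
Reactants: 32 the dioxolane tetraol
Product: 33 28-deacetylbelamcandal, (2Z)-2-[(1R,2S,5S,6R,10S)-1,10-dihydroxy-2-[(2E,4E)-1-hydroxy-10-methyl-6-methylideneundeca-2,4,9-trien-2-yl]-6-(3-hydroxypropyl)-10-methylspiro[4.5]decan-7-ylidene]propanal
Conditions: PPTS (cat.), acetone/H2O (10:1), rt
Reagents that add atoms: water, O
Why: Acetal hydrolysis; an α,β-unsaturated dioxolane opens under acid weak enough to leave the dienylic alcohol and the tertiary alcohol alone. The reaction is stopped at full conversion to limit acid-promoted isomerisation of the enal.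

## Compound list

1 | 3-ethoxycyclohex-2-en-1-one | CCOC1=CC(=O)CCC1 | starting material
2 | 3-ethoxy-6-methylcyclohex-2-en-1-one (racemic) | CCOC1=CC(=O)C(C)CC1 | intermediate
3 | (6S)-3-ethoxy-6-hydroxy-6-methylcyclohex-2-en-1-one | O[C@@]1(C)CCC(OCC)=CC1=O | intermediate
4 | (3-bromopropoxy)(tert-butyl)dimethylsilane | BrCCCO[Si](C)(C)C(C)(C)C | starting material
5 | (6S)-3-ethoxy-6-methyl-1-[3-(TBSO)propyl]cyclohex-2-ene-1,6-diol (both C1 epimers; not isolated) | O[C@@]1(C)CCC(OCC)=CC1(O)CCCO[Si](C)(C)C(C)(C)C | intermediate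
6 | (4S)-4-hydroxy-4-methyl-3-[3-(TBSO)propyl]cyclohex-2-en-1-one | O[C@@]1(C)CCC(=O)C=C1CCCO[Si](C)(C)C(C)(C)C | intermediate
7 | (bromomethyl)chlorodimethylsilane | C[Si](C)(Cl)CBr | starting material
8 | (4S)-4-{[(bromomethyl)dimethylsilyl]oxy}-4-methyl-3-[3-(TBSO)propyl]cyclohex-2-en-1-one | BrC[Si](C)(C)O[C@@]1(C)CCC(=O)C=C1CCCO[Si](C)(C)C(C)(C)C | intermediate
9 | (3aR,7aS)-2,2,7a-trimethyl-3a-[3-(TBSO)propyl]hexahydro-1,2-benzoxasilol-5(4H)-one (cis-fused) | C[Si]1(C)C[C@]2(CCCO[Si](C)(C)C(C)(C)C)CC(=O)CC[C@]2(C)O1 | intermediate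
10 | (3aR,7aS)-2,2,7a-trimethyl-3a-[3-(TBSO)propyl]-3,3a,4,7a-tetrahydro-1,2-benzoxasilol-5(2H)-one | C[Si]1(C)C[C@]2(CCCO[Si](C)(C)C(C)(C)C)CC(=O)C=C[C@]2(C)O1 | intermediate
11 | (3aR,4S,7aS)-4-allyl-2,2,7a-trimethyl-3a-[3-(TBSO)propyl]-3,3a,4,7a-tetrahydro-1,2-benzoxasilol-5(2H)-one | C[Si]1(C)C[C@]2(CCCO[Si](C)(C)C(C)(C)C)[C@H](CC=C)C(=O)C=C[C@]2(C)O1 | intermediate
12 | (3aR,4S,7aS)-4-allyl-2,2,7a-trimethyl-3a-[3-(TBSO)propyl]hexahydro-1,2-benzoxasilol-5(4H)-one | C[Si]1(C)C[C@]2(CCCO[Si](C)(C)C(C)(C)C)[C@H](CC=C)C(=O)CC[C@]2(C)O1 | intermediate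
13 | (3aR,4S,7aS)-4-allyl-5-(dibromomethylidene)-2,2,7a-trimethyl-3a-[3-(TBSO)propyl]octahydro-1,2-benzoxasilole | C[Si]1(C)C[C@]2(CCCO[Si](C)(C)C(C)(C)C)[C@H](CC=C)C(=C(Br)Br)CC[C@]2(C)O1 | intermediate
14 | (3aR,4S,5Z,7aS)-4-allyl-5-(1-bromoethylidene)-2,2,7a-trimethyl-3a-[3-(TBSO)propyl]octahydro-1,2-benzoxasilole | C[Si]1(C)C[C@]2(CCCO[Si](C)(C)C(C)(C)C)[C@H](CC=C)/C(=C(/C)Br)CC[C@]2(C)O1 | intermediate
15 | (2Z)-2-[(3aR,4R,7aS)-4-allyl-2,2,7a-trimethyl-3a-[3-(TBSO)propyl]hexahydro-1,2-benzoxasilol-5(4H)-ylidene]propanal | C[Si]1(C)C[C@]2(CCCO[Si](C)(C)C(C)(C)C)[C@H](CC=C)/C(=C(/C)C=O)CC[C@]2(C)O1 | intermediate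
16 | 2-[(1Z)-1-[(3aR,4R,7aS)-4-allyl-2,2,7a-trimethyl-3a-[3-(TBSO)propyl]hexahydro-1,2-benzoxasilol-5(4H)-ylidene]ethyl]-1,3-dioxolane | C[Si]1(C)C[C@]2(CCCO[Si](C)(C)C(C)(C)C)[C@H](CC=C)/C(=C(/C)C3OCCO3)CC[C@]2(C)O1 | intermediate
17 | 3-[(3aR,4R,5Z,7aS)-5-[1-(1,3-dioxolan-2-yl)ethylidene]-2,2,7a-trimethyl-3a-[3-(TBSO)propyl]octahydro-1,2-benzoxasilol-4-yl]propan-1-ol | C[Si]1(C)C[C@]2(CCCO[Si](C)(C)C(C)(C)C)[C@H](CCCO)/C(=C(/C)C3OCCO3)CC[C@]2(C)O1 | intermediate
18 | 3-[(3aR,4R,5Z,7aS)-5-[1-(1,3-dioxolan-2-yl)ethylidene]-2,2,7a-trimethyl-3a-[3-(TBSO)propyl]octahydro-1,2-benzoxasilol-4-yl]propyl 2,2-dimethylpropanoate | C[Si]1(C)C[C@]2(CCCO[Si](C)(C)C(C)(C)C)[C@H](CCCOC(=O)C(C)(C)C)/C(=C(/C)C3OCCO3)CC[C@]2(C)O1 | intermediate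
19 | 3-[(1R,2S,3S,6Z)-6-[1-(1,3-dioxolan-2-yl)ethylidene]-3-hydroxy-2-(hydroxymethyl)-2-(3-hydroxypropyl)-3-methylcyclohexyl]propyl 2,2-dimethylpropanoate | OCCC[C@]1([C@H](CCCOC(=O)C(C)(C)C)/C(=C(/C)C2OCCO2)CC[C@]1(C)O)CO | intermediate
20 | 3-[(1R,2R,3S,6Z)-6-[1-(1,3-dioxolan-2-yl)ethylidene]-2-formyl-3-hydroxy-3-methyl-2-(3-oxopropyl)cyclohexyl]propyl 2,2-dimethylpropanoate (not isolated) | O=CCC[C@]1([C@H](CCCOC(=O)C(C)(C)C)/C(=C(/C)C2OCCO2)CC[C@]1(C)O)C=O | intermediate
21 | methyl (2E)-5-[(1R,2R,3Z,6S)-3-[1-(1,3-dioxolan-2-yl)ethylidene]-1-formyl-6-hydroxy-6-methyl-2-[3-(PivO)propyl]cyclohexyl]pent-2-enoate | COC(=O)/C=C/CC[C@]1([C@H](CCCOC(=O)C(C)(C)C)/C(=C(/C)C2OCCO2)CC[C@]1(C)O)C=O | intermediate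
22 | methyl 2-[(1S,2S,5S,6R,7Z,10S)-7-[1-(1,3-dioxolan-2-yl)ethylidene]-1,10-dihydroxy-10-methyl-6-[3-(PivO)propyl]spiro[4.5]decan-2-yl]acetate | COC(=O)C[C@@H]1CC[C@]2([C@H](CCCOC(=O)C(C)(C)C)/C(=C(/C)C3OCCO3)CC[C@]2(C)O)[C@H]1O | intermediate
23 | methyl 2-[(2S,5R,6R,7Z,10S)-7-[1-(1,3-dioxolan-2-yl)ethylidene]-10-hydroxy-10-methyl-1-oxo-6-[3-(PivO)propyl]spiro[4.5]decan-2-yl]acetate | COC(=O)C[C@@H]1CC[C@]2([C@H](CCCOC(=O)C(C)(C)C)/C(=C(/C)C3OCCO3)CC[C@]2(C)O)C1=O | intermediate
24 | methyl 2-[(1R,2S,5S,6R,7Z,10S)-7-[1-(1,3-dioxolan-2-yl)ethylidene]-1,10-dihydroxy-10-methyl-6-[3-(PivO)propyl]spiro[4.5]decan-2-yl]acetate (not isolated) | COC(=O)C[C@@H]1CC[C@]2([C@H](CCCOC(=O)C(C)(C)C)/C(=C(/C)C3OCCO3)CC[C@]2(C)O)[C@@H]1O | intermediate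
25 | cis-fused γ-lactone (to O-1) of 2-[(1R,2S,5S,6R,7Z,10S)-7-[1-(1,3-dioxolan-2-yl)ethylidene]-1,10-dihydroxy-10-methyl-6-[3-(PivO)propyl]spiro[4.5]decan-2-yl]acetic acid | O=C1C[C@@H]2CC[C@]3([C@H](CCCOC(=O)C(C)(C)C)/C(=C(/C)C4OCCO4)CC[C@]3(C)O)[C@@H]2O1 | intermediate
26 | 6-methylhept-5-en-2-one | CC(=O)CCC=C(C)C | starting material
27 | 6-methylhepta-1,5-dien-2-yl trifluoromethanesulfonate | C=C(OS(=O)(=O)C(F)(F)F)CCC=C(C)C | intermediate
28 | (2E)-8-methyl-4-methylidenenona-2,7-dienal | O=C/C=C/C(=C)CCC=C(C)C | intermediate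
29 | lactone 25 bearing a (2E)-1-hydroxy-8-methyl-4-methylidenenona-2,7-dien-1-yl group on the lactone α-carbon (mixture at the two new centres) | O=C1C(C(O)/C=C/C(=C)CCC=C(C)C)[C@@H]2CC[C@]3([C@H](CCCOC(=O)C(C)(C)C)/C(=C(/C)C4OCCO4)CC[C@]3(C)O)[C@@H]2O1 | intermediate
30 | methanesulfonate of 29 at the new secondary hydroxyl (not isolated) | O=C1C(C(OS(C)(=O)=O)/C=C/C(=C)CCC=C(C)C)[C@@H]2CC[C@]3([C@H](CCCOC(=O)C(C)(C)C)/C(=C(/C)C4OCCO4)CC[C@]3(C)O)[C@@H]2O1 | intermediate
31 | lactone 25 bearing a (2E)-8-methyl-4-methylidenenona-2,7-dien-1-ylidene group on the lactone α-carbon, exocyclic alkene E | O=C1/C(=C/C=C/C(=C)CCC=C(C)C)[C@@H]2CC[C@]3([C@H](CCCOC(=O)C(C)(C)C)/C(=C(/C)C4OCCO4)CC[C@]3(C)O)[C@@H]2O1 | intermediate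
32 | 2-[(1Z)-1-[(1R,2S,5S,6R,10S)-1,10-dihydroxy-2-[(2E,4E)-1-hydroxy-10-methyl-6-methylideneundeca-2,4,9-trien-2-yl]-6-(3-hydroxypropyl)-10-methylspiro[4.5]decan-7-ylidene]ethyl]-1,3-dioxolane | C=C(/C=C/C=C(/CO)[C@@H]1CC[C@]2([C@H](CCCO)/C(=C(/C)C3OCCO3)CC[C@]2(C)O)[C@@H]1O)CCC=C(C)C | intermediate
33 | 28-deacetylbelamcandal, (2Z)-2-[(1R,2S,5S,6R,10S)-1,10-dihydroxy-2-[(2E,4E)-1-hydroxy-10-methyl-6-methylideneundeca-2,4,9-trien-2-yl]-6-(3-hydroxypropyl)-10-methylspiro[4.5]decan-7-ylidene]propanal | C=C(/C=C/C=C(/CO)[C@@H]1CC[C@]2([C@H](CCCO)/C(=C(/C)C=O)CC[C@]2(C)O)[C@@H]1O)CCC=C(C)C | target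

## Step count and least certain steps

Total step count: 25. Longest linear sequence: 23 steps (steps 1–19 and 22–25); steps 20–21 make fragment 28.

**Step 5 (key step).** The silylmethyl radical may be reduced before it closes onto the fully substituted β-carbon, because that closure creates a quaternary centre and may be slow. The fallback forms the same bond by an ionic route. It sets out from 6: the alcohol is deprotonated and treated with (i-PrO)Me2SiCH2MgCl, whose magnesium alkoxide-directed conjugate addition delivers the silylmethyl group to the face of the oxygen and gives the open ketone (3R,4S)-3-{[dimethyl(propan-2-yloxy)silyl]methyl}-4-hydroxy-4-methyl-3-[3-(TBSO)propyl]cyclohexan-1-one F1. A trace of acid closes F1 to the oxasilolane, and the route is rejoined at 9.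

**Step 2.** The oxygen transfer may show insufficient facial discrimination on this enolate. The fallback is an asymmetric Rubottom oxidation. It sets out from 2, which is converted with Me3SiOTf and Et3N into the dienol ether 1-ethoxy-4-methyl-3-(trimethylsilyloxy)cyclohexa-1,3-diene F2. Shi epoxidation of F2 (fructose-derived ketone, KHSO5) at the more electron-rich silyloxy alkene, followed by collapse of the silyloxy epoxide, returns to the route at 3.

**Step 7.** Facial selectivity in the allylation may be poor or reversed, with the allyl group entering on the side of the arm. The fallback exchanges the order in which the two bonds at C6 are made. It sets out from 10; if the alkylation gives mainly the C6 epimer (3aR,4R,7aS)-4-allyl-2,2,7a-trimethyl-3a-[3-(TBSO)propyl]-3,3a,4,7a-tetrahydro-1,2-benzoxasilol-5(2H)-one F3, its dienolate is re-formed with LiN(i-Pr)2 and protonated kinetically with a hindered phenol. The proton then enters from the face the electrophile preferred, which puts the allyl group on the required face and returns to the route at 11.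

**Step 9.** The hindered, α-branched ketone may fail to olefinate or may enolise and epimerise at C6, and the site selection of step 10 depends on this dibromide. The fallback gives up geometric control for reliability. It sets out from 12: addition of 2-lithio-1-ethoxyprop-1-ene (from the bromide and t-BuLi, with CeCl3) gives the tertiary allylic alcohol F4, the adduct of 12 at C7 carrying a 1-ethoxyprop-1-en-2-yl group. Dilute acid converts F4 into the enal as a mixture of 15 and its geometric isomer, the (2E)-enal F5. The isomers are separated, F5 is re-equilibrated photochemically and recycled, and the route is rejoined at 15.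

**Step 17.** Facial discrimination at C2 in the ketyl closure may be low, or the aldehyde may simply be reduced. The fallback changes the ring closure from a radical anion to an acyl anion equivalent. It sets out from 21, which undergoes an intramolecular Stetter reaction under a chiral aminoindanol-derived triazolium carbene; the catalyst, not the substrate, then sets C2, and the cyclopentanone is formed directly, rejoining the route at 23. No new compound is involved.

## Further compounds

F1 | step 5 | (3R,4S)-3-{[dimethyl(propan-2-yloxy)silyl]methyl}-4-hydroxy-4-methyl-3-[3-(TBSO)propyl]cyclohexan-1-one | CC(C)O[Si](C)(C)C[C@]1(CCCO[Si](C)(C)C(C)(C)C)CC(=O)CC[C@]1(C)O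
F2 | step 2 | 1-ethoxy-4-methyl-3-(trimethylsilyloxy)cyclohexa-1,3-diene | CCOC1=CC(O[Si](C)(C)C)=C(C)CC1
F3 | step 7 | (3aR,4R,7aS)-4-allyl-2,2,7a-trimethyl-3a-[3-(TBSO)propyl]-3,3a,4,7a-tetrahydro-1,2-benzoxasilol-5(2H)-one | C[Si]1(C)C[C@]2(CCCO[Si](C)(C)C(C)(C)C)[C@@H](CC=C)C(=O)C=C[C@]2(C)O1
F4 | step 9 | (3aR,4S,7aS)-4-allyl-5-(1-ethoxyprop-1-en-2-yl)-2,2,7a-trimethyl-3a-[3-(TBSO)propyl]octahydro-1,2-benzoxasilol-5-ol (mixture at C5 and at the enol ether) | C[Si]1(C)C[C@]2(CCCO[Si](C)(C)C(C)(C)C)[C@H](CC=C)C(O)(C(C)=COCC)CC[C@]2(C)O1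
F5 | step 9 | (2E)-2-[(3aR,4R,7aS)-4-allyl-2,2,7a-trimethyl-3a-[3-(TBSO)propyl]hexahydro-1,2-benzoxasilol-5(4H)-ylidene]propanal | C[Si]1(C)C[C@]2(CCCO[Si](C)(C)C(C)(C)C)[C@H](CC=C)/C(=C(\C)C=O)CC[C@]2(C)O1
F0 | step 17 | none | none
A1 | alternative 1 | cycloheptene-fused spiro lactone acetonide, product of the ring-closing metathesis | O=C1C[C@@H]2CC[C@]3([C@@H]4CC[C@H]5OC(C)(C)O[C@@H]5C(C)=C4CC[C@]3(C)O)[C@@H]2O1
A2 | alternative 1 | diene precursor of A1 with a ring-A exocyclic methylene and a chain ending in an isopropenyl group next to the acetonide | O=C1C[C@@H]2CC[C@]3([C@H](CC[C@H]4OC(C)(C)O[C@@H]4C(C)=C)C(=C)CC[C@]3(C)O)[C@@H]2O1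
A3 | alternative 2 | 2-acetylcyclopentan-1-one | CC(=O)C1CCCC1=O
A4 | alternative 2 | (2E)-6-(tert-butyldimethylsilyloxy)hex-2-enal | O=C/C=C/CCCO[Si](C)(C)C(C)(C)C
A5 | alternative 2 | 10-[3-(tert-butyldimethylsilyloxy)propyl]spiro[4.5]dec-7-ene-1,6-dione, product of the Michael–aldol spiroannulation | C1CC[C@]2([C@H](CCCO[Si](C)(C)C(C)(C)C)CC=CC2=O)C1=O
A6 | alternative 3 | 7,7-(ethylenedioxy)-10-methylspiro[4.5]dec-1-en-10-yl acetate, configured at C5 and C10 as in the target | C1=CCC[C@]12CC3(OCCO3)CC[C@]2(C)OC(C)=O
A7 | alternative 3 | cis-fused γ-lactone on ring B with ring-A ketal and tertiary acetate, product of the oxidative lactone annulation | O=C1C[C@@H]2CC[C@]3(CC4(OCCO4)CC[C@]3(C)OC(C)=O)[C@@H]2O1
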